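The flavanone is read as the hydroacylation isomer of an achiral ortho-(1-arylvinyloxy)benzaldehyde. Everything rests on disconnecting ring C between the C3 methylene and the C4 carbonyl carbon, exploiting that C4 sits on ring A ortho to the O1 ether oxygen and that C2, the only stereocentre, carries H, O1 and ring B. In one redox-neutral operation a chiral cationic rhodium bisphosphine catalyst adds the formyl C–H across the C2=C3 enol ether double bond, closing ring C and setting C2 (S) by hydride delivery. The precursor is 2-[1-(3,4-dimethoxyphenyl)vinyloxy]-3,5-diprenylbenzaldehyde with its 4-hydroxyl masked as a methoxymethyl ether.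

Key step: step 5

Numbering used: flavanone numbering (O1, C2, C3, C4; ring A = fused benzo ring, ring B = 3,4-dimethoxyphenyl, ring C = pyranone).

The bisphosphine enantiomer is chosen to deliver hydride to the Re face of C2 of the enol ether.

Step 1
Reactants: 1 2,4-dihydroxybenzaldehyde; 2 prenyl bromide (1-bromo-3-methylbut-2-ene, 2.3 equiv)
Product: 3 2,4-dihydroxy-3,5-bis(3-methylbut-2-en-1-yl)benzaldehyde
Conditions: KOH (10 % aq), 0 °C to rt
Reagents that add atoms: none
Why: Phenoxide C-allylation in water, where the solvated oxygen is a poor nucleophile, should place the prenyl groups on the two free activated ring carbons C3 and C5 of the resorcinol unit; mono-C- and O-alkylated material is removed by chromatography and modest efficiency is expected.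

Step 2
Reactants: 3 2,4-dihydroxy-3,5-bis(3-methylbut-2-en-1-yl)benzaldehyde
Product: 4 2-hydroxy-4-(methoxymethoxy)-3,5-bis(3-methylbut-2-en-1-yl)benzaldehyde
Conditions: MOMCl (1.1 equiv), iPr2NEt, CH2Cl2, 0 °C to rt
Reagents that add atoms: chloromethyl methyl ether (MOMCl), COCCl
Why: Williamson-type O-alkylation; the 2-OH is tied up in a hydrogen bond to the formyl group, so the more acidic 4-OH para to the aldehyde should be the one alkylated.

Step 3
Reactants: 5 1-(3,4-dimethoxyphenyl)ethanone
Product: 6 4-(1-bromovinyl)-1,2-dimethoxybenzene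
Conditions: P(OPh)3, Br2, CH2Cl2, −60 °C; then 5, Et3N, −60 °C to reflux; used freshly prepared
Reagents that add atoms: bromine, BrBr
Why: Ketone to vinyl bromide conversion with the preformed triphenyl phosphite–bromine adduct (oxygen activation, bromide addition, amine-induced elimination); no free Br2 remains to brominate the electron-rich ring.

Step 4
Reactants: 4 2-hydroxy-4-(methoxymethoxy)-3,5-bis(3-methylbut-2-en-1-yl)benzaldehyde; 6 4-(1-bromovinyl)-1,2-dimethoxybenzene (1.5 equiv)
Product: 7 2-{[1-(3,4-dimethoxyphenyl)vinyl]oxy}-4-(methoxymethoxy)-3,5-bis(3-methylbut-2-en-1-yl)benzaldehyde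
Conditions: CuI (20 mol %), N,N-dimethylglycine hydrochloride (40 mol %), Cs2CO3, 1,4-dioxane, 90 °C; chromatography on Et3N-deactivated silica
Reagents that add atoms: none
Why: Ullmann-type copper-catalysed C–O coupling of a phenol with a vinyl bromide, which tolerates the aldehyde, acetal and prenyl groups; the acidic salicylaldehyde phenol is fully deprotonated by Cs2CO3.

Step 5
Reactants: 7 2-{[1-(3,4-dimethoxyphenyl)vinyl]oxy}-4-(methoxymethoxy)-3,5-bis(3-methylbut-2-en-1-yl)benzaldehyde
Product: 8 (2S)-2-(3,4-dimethoxyphenyl)-7-(methoxymethoxy)-6,8-bis(3-methylbut-2-en-1-yl)chroman-4-one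
Conditions: [Rh(cod)Cl]2 (2.5 mol %), DTBM-SEGPHOS (5.5 mol %, the enantiomer that gives 2S), NaB[3,5-(CF3)2C6H3]4 (5 mol %), 1,4-dioxane, 80 °C
Reagents that add atoms: none
Why: Proposed new method: oxidative addition of the formyl C–H bond of 7 to the cationic monovalent rhodium bisphosphine complex gives an acyl hydride of trivalent rhodium, the hydride is transferred to C2 of the coordinated 1,1-disubstituted enol ether, and C–C reductive elimination from the resulting seven-membered acyl alkyl rhodacycle forms the C3–C4 bond. The closest known reaction type is the rhodium-bisphosphine-catalysed enantioselective intramolecular hydroacylation of 1,1-disubstituted alkenes in ortho-allyl- and ortho-isopropenylbenzaldehydes to benzo-fused six- and five-membered ketones; an aryl enol ether as the alkene partner is the untested element. Ring C closes in the 6-endo-trig mode, both alkene carbons becoming ring members. The new stereocentre C2 is controlled by the chiral bisphosphine, which fixes the face of the enol ether that receives the hydride; delivery to the Re face of C2 gives the 2S configuration. The step needs acyl transfer to the terminal CH2 and not 5-exo closure to a 2-aryl-2-methylbenzofuran-3-one, and the 1,1-disubstitution secures this because the alternative demands a tertiary alkyl rhodium and reductive elimination to a quaternary carbon. The prenyl double bonds are trisubstituted and meta to the formyl group, so they cannot compete, and the non-coordinating counter-ion keeps a free coordination site that disfavours decarbonylation.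

Step 6
Reactants: 8 (2S)-2-(3,4-dimethoxyphenyl)-7-(methoxymethoxy)-6,8-bis(3-methylbut-2-en-1-yl)chroman-4-one
Product: 9 (2S)-2-(3,4-dimethoxyphenyl)-7-hydroxy-6,8-bis(3-methylbut-2-en-1-yl)chroman-4-one (IN0946)
Conditions: HCl (3 M aq, few equiv), MeOH, 40 °C, short reaction time
Reagents that add atoms: none
Why: Acid-catalysed methanolysis of the aryl methoxymethyl acetal; C2 cannot epimerise by enolisation and flavanones do not ring-open under mild acid, so the configuration should be retained, while brief mild conditions limit acid cyclisation of the prenyl groups onto the 7-OH.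

Compound list
1 | 2,4-dihydroxybenzaldehyde | O=Cc1ccc(O)cc1O | starting material
2 | prenyl bromide (1-bromo-3-methylbut-2-ene) | CC(C)=CCBr | starting material
3 | 2,4-dihydroxy-3,5-bis(3-methylbut-2-en-1-yl)benzaldehyde | O=Cc1cc(CC=C(C)C)c(O)c(CC=C(C)C)c1O | intermediate
4 | 2-hydroxy-4-(methoxymethoxy)-3,5-bis(3-methylbut-2-en-1-yl)benzaldehyde | O=Cc1cc(CC=C(C)C)c(OCOC)c(CC=C(C)C)c1O | intermediate
5 | 1-(3,4-dimethoxyphenyl)ethanone | CC(=O)c1ccc(OC)c(OC)c1 | starting material
6 | 4-(1-bromovinyl)-1,2-dimethoxybenzene | C=C(Br)c1ccc(OC)c(OC)c1 | intermediate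
7 | 2-{[1-(3,4-dimethoxyphenyl)vinyl]oxy}-4-(methoxymethoxy)-3,5-bis(3-methylbut-2-en-1-yl)benzaldehyde | COc1ccc(C(=C)Oc2c(C=O)cc(CC=C(C)C)c(OCOC)c2CC=C(C)C)cc1OC | intermediate
8 | (2S)-2-(3,4-dimethoxyphenyl)-7-(methoxymethoxy)-6,8-bis(3-methylbut-2-en-1-yl)chroman-4-one | COc1ccc([C@@H]2CC(=O)c3cc(CC=C(C)C)c(OCOC)c(CC=C(C)C)c3O2)cc1OC | intermediate
9 | (2S)-2-(3,4-dimethoxyphenyl)-7-hydroxy-6,8-bis(3-methylbut-2-en-1-yl)chroman-4-one (IN0946) | COc1ccc([C@@H]2CC(=O)c3cc(CC=C(C)C)c(O)c(CC=C(C)C)c3O2)cc1OC | target

Total step count: 6. Longest linear sequence: 5 steps (steps 1, 2, 4, 5, 6).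

Steps most likely to fail

Step 5 (Proposed new method). The acyl rhodium hydride may decarbonylate, the alkyl rhodium intermediate may lose the β-aryloxy group, or hydride delivery may show poor facial selectivity. The fallback uses known chemistry, sets the stereocentre first and closes the same C3–C4 bond by carbene-catalysed acylation of an alkyl halide. It sets out from 4. Commercial 2-bromo-1-(3,4-dimethoxyphenyl)ethanone is reduced with BH3·SMe2 and the (S)-2-methyl-CBS-oxazaborolidine, which should give (S)-2-bromo-1-(3,4-dimethoxyphenyl)ethanol F1. Mitsunobu etherification of phenol 4 with F1 (PPh3, DIAD, THF, 0 °C) proceeds with inversion and should give (R)-2-[2-bromo-1-(3,4-dimethoxyphenyl)ethoxy]-4-(methoxymethoxy)-3,5-bis(3-methylbut-2-en-1-yl)benzaldehyde F2. A thiazolium precatalyst (3-benzyl-5-(2-hydroxyethyl)-4-methylthiazolium chloride) with DBU in 1,4-dioxane then converts the aldehyde into its Breslow intermediate, which displaces the primary bromide in a 6-exo-tet closure. This reaction type is known for 2-(2-sulfonyloxyethoxy)benzaldehydes giving chroman-4-ones, and the bromide is expected to serve as the leaving group in the same way. The fallback comes back to the route at 8.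

Step 4. C–O coupling may be slow at the doubly ortho-substituted, copper-chelating salicylaldehyde phenoxide, so that base-induced dehydrobromination of 6 takes over. The fallback sets out from 4 and replaces the cross-coupling by alkylation and elimination. NaBH4 reduction of commercial 2-bromo-1-(3,4-dimethoxyphenyl)ethanone gives racemic 2-bromo-1-(3,4-dimethoxyphenyl)ethanol F3. Mitsunobu etherification of 4 with F3 (PPh3, DIAD, THF) gives racemic 2-[2-bromo-1-(3,4-dimethoxyphenyl)ethoxy]-4-(methoxymethoxy)-3,5-bis(3-methylbut-2-en-1-yl)benzaldehyde F4. E2 elimination of HBr with KOtBu in THF at −20 °C removes the only β-hydrogen, the benzylic one, and comes back to the route at 7.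

Step 1. Alkylation may be incomplete or misdirected (mono-C-alkylation, O-alkylation, cyclisation of a prenyl group onto a neighbouring hydroxyl). The fallback sets out from 1 and fixes the regiochemistry by halogenation. Bromination (Br2, AcOH, rt) at the two activated positions gives 3,5-dibromo-2,4-dihydroxybenzaldehyde F5. A double Stille coupling with tributyl(3-methylbut-2-en-1-yl)stannane (Pd(PPh3)4, a complex of zerovalent palladium, DMF, 90 °C) then comes back to the route at 3.

Further compounds
F1 | step 5 | (S)-2-bromo-1-(3,4-dimethoxyphenyl)ethanol | O[C@H](CBr)c1ccc(OC)c(OC)c1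
F2 | step 5 | (R)-2-[2-bromo-1-(3,4-dimethoxyphenyl)ethoxy]-4-(methoxymethoxy)-3,5-bis(3-methylbut-2-en-1-yl)benzaldehyde | COc1ccc([C@H](CBr)Oc2c(C=O)cc(CC=C(C)C)c(OCOC)c2CC=C(C)C)cc1OC
F3 | step 4 | racemic 2-bromo-1-(3,4-dimethoxyphenyl)ethanol | OC(CBr)c1ccc(OC)c(OC)c1
F4 | step 4 | racemic 2-[2-bromo-1-(3,4-dimethoxyphenyl)ethoxy]-4-(methoxymethoxy)-3,5-bis(3-methylbut-2-en-1-yl)benzaldehyde | COc1ccc(C(CBr)Oc2c(C=O)cc(CC=C(C)C)c(OCOC)c2CC=C(C)C)cc1OC
F5 | step 1 | 3,5-dibromo-2,4-dihydroxybenzaldehyde | O=Cc1cc(Br)c(O)c(Br)c1O
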